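**Retrosynthetic overview**

1. Locants follow briarane numbering: ring A = cyclohexene C1/C10–C14, ring B = ten-membered carbocycle C1–C10, ring C = butenolide C7/C8/C17/C19/O.
2. Ring C and its C6=C7 enol-lactone alkene are unmasked last from a 2,3,4-trisubstituted furan (singlet oxygen, then dehydration); the ten-membered ring enforces the C5/C8-cis alkene geometry.
3. Key disconnection C1–C2: the anti-1,3-dioxygenated array O–C2–C1(quaternary, Me)–C14–O that straddles the A/B fusion, with the isovalerate on O2, is an aldol–Tishchenko retron. Ring B is therefore closed by a samarium Reformatsky aldol of a ring-A α-bromo ketone (C14=O, C1–Br) onto the C2 aldehyde, trapped in the same flask by Evans–Tishchenko reduction with isovaleraldehyde.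
4. C8–C9 by Negishi coupling; ring A with C9 from 2,6-dimethylbenzoic acid (C10 lies between the methyl-bearing C1 and C11) by Birch dearomatization and desymmetrizing Shi epoxidation; C2–C7 with the C5 stereocenter from (S)-linalool; furan by alkynediol iodocyclization.
5. Ring order: ring A (arene, step 1), ring C as furan (step 10), ring B (step 15).

Key step: step 15

Remark: (S)-(+)-linalool and the L-fructose-derived Shi ketone are taken as purchasable single enantiomers; the sense of induction in step 3 is assigned from the spiro transition-state model, and the D-fructose-derived ketone would be used if it proved opposite.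

**Route**

Step 1
Reactants: 1 2,6-dimethylbenzoic acid
Product: 2 2,6-dimethylcyclohexa-2,5-diene-1-carboxylic acid
Conditions: Li, NH3(l)/THF, −78 °C; then NH4Cl
Reagents that add atoms: none
Why: Birch reduction of a benzoic acid protonates the carboxyl-bearing carbon and its para carbon, so the dearomatized ring should be the prochiral skipped diene with both methyl groups on the alkenes, already holding C9, C10–C14, C1 and both ring methyl groups.

Step 2
Reactants: 2 2,6-dimethylcyclohexa-2,5-diene-1-carboxylic acid
Product: 3 (2,6-dimethylcyclohexa-2,5-dien-1-yl)methanol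
Conditions: LiAlH4, THF, 0 °C → rt
Reagents that add atoms: none
Why: Hydride reduction of the carboxylic acid to the primary alcohol (C9); the isolated alkenes are inert and no stereocenter is present.

Step 3
Reactants: 3 (2,6-dimethylcyclohexa-2,5-dien-1-yl)methanol
Product: 4 [(1R,2R,6S)-1,3-dimethyl-7-oxabicyclo[4.1.0]hept-3-en-2-yl]methanol (epoxide trans to CH2OH)
Conditions: L-fructose-derived Shi ketone (30 mol%), KHSO5 (Oxone, 1.0 equiv), K2CO3, Bu4NHSO4, MeCN/dimethoxymethane/aq. buffer (pH 10.5), 0 °C
Reagents that add atoms: potassium peroxymonosulfate (KHSO5), [K+].[O-]S(=O)(=O)OO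
Why: Shi asymmetric epoxidation of a trisubstituted alkene: the chiral dioxirane attacks opposite faces of the two enantiotopic ring alkenes, and only on one of them is that face anti to the CH2OH group, so one alkene should be epoxidized selectively, which sets C10 (the epoxide carbons C1 and C14 are transient).

Step 4
Reactants: 4 [(1R,2R,6S)-1,3-dimethyl-7-oxabicyclo[4.1.0]hept-3-en-2-yl]methanol
Product: 5 2-(iodomethyl)-1,3-dimethyl-7-oxabicyclo[4.1.0]hept-3-ene (ring configured as in 4)
Conditions: I2, PPh3, imidazole, CH2Cl2, 0 °C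
Reagents that add atoms: iodine, II
Why: Appel iodination of the primary alcohol under neutral conditions that the trisubstituted epoxide and the alkene should survive; the substitution is at CH2 and no stereocenter is touched.

Step 5
Reactants: 6 (S)-(+)-linalool
Product: 7 (3S)-3,7-dimethyl-3-(triethylsilyloxy)octa-1,6-diene
Conditions: TESOTf, 2,6-lutidine, CH2Cl2, −78 → 0 °C
Reagents that add atoms: triethylsilyl triflate, CC[Si](CC)(CC)OS(=O)(=O)C(F)(F)F
Why: Silylation of the hindered tertiary alcohol with a silyl triflate; C5 (S) comes from the chiral pool and its C–O bond is never broken afterwards.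

Step 6
Reactants: 7 (3S)-3,7-dimethyl-3-(triethylsilyloxy)octa-1,6-diene
Product: 9 (3S)-3,7-dimethyl-3-(triethylsilyloxy)oct-6-en-1-ol, via B-alkyl-9-BBN borane 8 (not isolated)
Conditions: 9-BBN, THF, 0 °C → rt; then NaOH, H2O2, 0 °C
Reagents that add atoms: hydrogen peroxide, OO
Why: Hydroboration–oxidation: 9-BBN should add anti-Markovnikov to the monosubstituted vinyl group only and leave the trisubstituted alkene, turning the vinyl terminus into the primary alcohol carbon C7.

Step 7
Reactants: 9 (3S)-3,7-dimethyl-3-(triethylsilyloxy)oct-6-en-1-ol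
Product: 10 (3S)-3,7-dimethyl-3-(triethylsilyloxy)oct-6-enal
Conditions: Dess–Martin periodinane, NaHCO3, CH2Cl2, 0 °C → rt
Reagents that add atoms: none
Why: Dess–Martin oxidation of the primary alcohol under buffered, non-basic conditions, so the β-silyloxy aldehyde should not eliminate.

Step 8
Reactants: 10 (3S)-3,7-dimethyl-3-(triethylsilyloxy)oct-6-enal
Product: 11 (4S)-4,8-dimethyl-4-(triethylsilyloxy)non-7-en-1-yne
Conditions: dimethyl (1-diazo-2-oxopropyl)phosphonate, K2CO3, MeOH, 0 °C → rt
Reagents that add atoms: dimethyl (1-diazo-2-oxopropyl)phosphonate, CC(=O)C(=[N+]=[N-])P(=O)(OC)OC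
Why: Seyferth–Gilbert homologation with the Ohira–Bestmann reagent adds C8 as the alkyne terminus; the mild K2CO3/MeOH conditions are tolerated by the tertiary silyl ether.

Step 9
Reactants: 11 (4S)-4,8-dimethyl-4-(triethylsilyloxy)non-7-en-1-yne; 12 acetoxyacetone
Product: 14 (6S)-2,6,10-trimethyl-6-(triethylsilyloxy)undec-9-en-3-yne-1,2-diol (both epimers at C2), via acetate adduct 13 (not isolated)
Conditions: n-BuLi, THF, −78 °C; CeCl3; then 12, −78 °C; then K2CO3, MeOH, rt
Reagents that add atoms: none
Why: 1,2-Addition of the cerium acetylide to the ketone of 12 (the organocerium suppresses enolization and ester attack), then methanolysis of the acetate, should give the 3-alkyne-1,2-diol that brings in C17, C18 and C19; the new carbinol center is lost in step 10.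

Step 10
Reactants: 14 (6S)-2,6,10-trimethyl-6-(triethylsilyloxy)undec-9-en-3-yne-1,2-diol
Product: 16 2-[(2S)-2,6-dimethyl-2-(triethylsilyloxy)hept-5-en-1-yl]-3-iodo-4-methylfuran, via iododihydrofuranol 15 (not isolated)
Conditions: I2, NaHCO3, MeCN, 0 °C → rt
Reagents that add atoms: iodine, II
Why: Electrophilic 5-endo-dig iodocyclization of a 3-alkyne-1,2-diol (the primary hydroxyl attacks C7, iodine ends on C8) followed by spontaneous dehydration should give the β-iodofuran, ring C at the furan oxidation level; the hindered silyl ether is a much poorer nucleophile than the free hydroxyl.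

Step 11
Reactants: 16 2-[(2S)-2,6-dimethyl-2-(triethylsilyloxy)hept-5-en-1-yl]-3-iodo-4-methylfuran
Product: 18 (4S)-5-(3-iodo-4-methylfuran-2-yl)-4-methyl-4-(triethylsilyloxy)pentanal, via vicinal diol 17 (not isolated)
Conditions: OsO4 (2 mol%), NaIO4, 2,6-lutidine, dioxane/H2O, rt
Reagents that add atoms: sodium periodate (NaIO4), [Na+].[O-]I(=O)(=O)=O (oxygen delivered through catalytic OsO4)
Why: Lemieux–Johnson cleavage (dihydroxylation, then periodate glycol cleavage) of the electron-rich trisubstituted alkene unveils the C2 aldehyde and releases acetone; the aromatic iodofuran should be inert to OsO4 here.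

Step 12
Reactants: 5 2-(iodomethyl)-1,3-dimethyl-7-oxabicyclo[4.1.0]hept-3-ene; 18 (4S)-5-(3-iodo-4-methylfuran-2-yl)-4-methyl-4-(triethylsilyloxy)pentanal
Product: 20 (4S)-5-{3-[(1,3-dimethyl-7-oxabicyclo[4.1.0]hept-3-en-2-yl)methyl]-4-methylfuran-2-yl}-4-methyl-4-(triethylsilyloxy)pentanal (bicycle configured as in 4), via alkylzinc iodide 19 (not isolated)
Conditions: 5, Zn dust (I2-activated), DMA, 40 °C; then 18, Pd2(dba)3 (2.5 mol%), SPhos (10 mol%), THF, 40 °C
Reagents that add atoms: none
Why: Negishi sp3–sp2 cross-coupling forms C8–C9: the alkylzinc iodide tolerates aldehyde, epoxide and silyl ether, and reductive elimination from the biarylphosphine palladium complex should outrun β-hydride elimination; no stereocenter is touched.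

Step 13
Reactants: 20 epoxy aldehyde
Product: 21 (4S)-5-{3-[(6-bromo-5-hydroxy-2,6-dimethylcyclohex-2-en-1-yl)methyl]-4-methylfuran-2-yl}-4-methyl-4-(triethylsilyloxy)pentanal (Br on C1 trans to OH on C14; C10 as in 4)
Conditions: 48% aq. HBr (1.1 equiv), THF, −20 °C; NaHCO3 quench
Reagents that add atoms: hydrogen bromide, Br
Why: Acid-promoted halohydrin formation: the protonated trisubstituted epoxide opens with SN1 character at the tertiary carbon, so bromide should enter at C1 anti to the oxygen that stays on C14; both centers are erased in steps 14 and 15 and only the regiochemistry matters.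

Step 14
Reactants: 21 bromohydrin aldehyde
Product: 22 (4S)-5-{3-[(6-bromo-2,6-dimethyl-5-oxocyclohex-2-en-1-yl)methyl]-4-methylfuran-2-yl}-4-methyl-4-(triethylsilyloxy)pentanal
Conditions: Dess–Martin periodinane, NaHCO3, CH2Cl2, 0 °C
Reagents that add atoms: none
Why: Dess–Martin oxidation of the secondary alcohol gives the tertiary α-bromo ketone under buffered conditions that avoid base-induced loss of HBr; the aldehyde is not oxidized further.

Step 15
Reactants: 22 α-bromo ketone aldehyde; 23 3-methylbutanal (isovaleraldehyde)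
Product: 27 furan-fused A/B bicycle with C2 3-methylbutanoate/C14 hydroxyl/C5 OSiEt3 (all five stereocenters as in the target), via samarium enolate 24 (not isolated), via samarium aldolate 25 (not isolated), via samarium hemiacetal 26 (not isolated)
Conditions: 22 added slowly to SmI2 (2.5 equiv), THF (5 mM), −78 °C; then 23 (10 equiv), −78 → −10 °C; aq. NaHCO3
Reagents that add atoms: none
Why: Two single-electron transfers from SmI2 cleave the C1–Br bond and give the regiodefined trivalent samarium enolate 24; the closest known reaction types are the SmI2-mediated intramolecular Reformatsky aldol used for eight- to fourteen-membered rings and the aldol–Tishchenko (Evans–Tishchenko) hydride transfer, here run in one flask. The enolate carbon C1 adds to the tethered C2 aldehyde through a samarium-chelated Zimmerman–Traxler chair, closing ring B (C1–C10) in a 10-exo-trig mode. C1 is set by attack on the enolate face anti to the pseudoaxial C10–C9 bond (A(1,2) strain with the C1 methyl group), which gives the trans ring fusion, and C2 by the equatorial position of the C3 chain in that chair. Aldolate 25 adds to 23 to give hemiacetal 26, whose C–H is delivered through a six-membered chair to the face of the C14 carbonyl syn to the C1 methyl group, so the new hydroxyl is axial, 1,3-anti to O2, and the 3-methylbutanoyl group ends on O2 only. The step needs ring closure to outrun intermolecular aldol, pinacol reduction of the aldehyde and retro-aldol: slow addition into excess SmI2 at high dilution, the much faster reduction of the tertiary α-bromo ketone than of the aldehyde, the furan (C7–C8) that holds C6 and C9 cis and removes two rotors, and the irreversible hydride transfer are expected to secure this. Regioselective enolization toward C1, not attainable by deprotonation next to the C11=C12 alkene, is secured by the position of the bromide.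

Step 16
Reactants: 27 furan-fused A/B bicycle (C14 hydroxyl)
Product: 28 C14 acetate of 27
Conditions: Ac2O, DMAP, Et3N, CH2Cl2, rt
Reagents that add atoms: acetic anhydride, CC(=O)OC(C)=O
Why: DMAP-catalysed acetylation of the axial C14 alcohol, run directly after step 15 to forestall 1,3-migration of the 3-methylbutanoyl group; the C5 oxygen is silylated and cannot compete.

Step 17
Reactants: 28 C14 acetate (furan)
Product: 30 γ-hydroxybutenolide (C19 lactone carbonyl; C7 hemiketal; both C7 epimers), via furan endoperoxide 29 (not isolated)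
Conditions: O2, hν (visible), tetraphenylporphyrin (cat.), i-Pr2NEt, CH2Cl2, −78 °C
Reagents that add atoms: dioxygen, O=O
Why: Singlet-oxygen [4+2] cycloaddition to the electron-rich furan (far faster than the ene reaction of the C11=C12 alkene) and amine-induced Kornblum–DeLaMare-type fragmentation of the endoperoxide: the only furan α-hydrogen is on C19, so C19 should become the lactone carbonyl and C7 the hemiketal carbon.

Step 18
Reactants: 30 γ-hydroxybutenolide
Product: 31 O5-triethylsilyl ether of the target
Conditions: MsCl, Et3N, CH2Cl2, −20 → 0 °C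
Reagents that add atoms: none
Why: Sulfonylation–elimination (dehydration) of the hemiketal to the enol lactone: only C6 carries β-hydrogens, and within the ten-membered ring the C6=C7 bond can only form with C5 cis to C8, which is the required geometry.

Step 19
Reactants: 31 O5-triethylsilyl ether of the target
Product: 32 CNP0208239.1 (target; 1S,2S,5S,10S,14S in briarane numbering)
Conditions: Et3N·3HF, MeCN, rt
Reagents that add atoms: none
Why: Fluoride-mediated desilylation under nearly neutral conditions should free the tertiary allylic alcohol without ionizing it or touching the two esters and the enol lactone.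

**Compound list**

1 | 2,6-dimethylbenzoic acid | Cc1cccc(C)c1C(=O)O | starting material
2 | 2,6-dimethylcyclohexa-2,5-diene-1-carboxylic acid | OC(=O)C1C(C)=CCC=C1C | intermediate
3 | (2,6-dimethylcyclohexa-2,5-dien-1-yl)methanol | OCC1C(C)=CCC=C1C | intermediate
4 | [(1R,2R,6S)-1,3-dimethyl-7-oxabicyclo[4.1.0]hept-3-en-2-yl]methanol | OC[C@H]1C(C)=CC[C@@H]2O[C@]12C | intermediate
5 | 2-(iodomethyl)-1,3-dimethyl-7-oxabicyclo[4.1.0]hept-3-ene, ring configured as in 4 | IC[C@H]1C(C)=CC[C@@H]2O[C@]12C | intermediate
6 | (S)-(+)-linalool | C=C[C@@](C)(O)CCC=C(C)C | starting material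
7 | (3S)-3,7-dimethyl-3-(triethylsilyloxy)octa-1,6-diene | C=C[C@@](C)(O[Si](CC)(CC)CC)CCC=C(C)C | intermediate
8 | 9-[(3R)-3,7-dimethyl-3-(triethylsilyloxy)oct-6-en-1-yl]-9-borabicyclo[3.3.1]nonane | C1CC2CCCC(C1)B2CC[C@@](C)(O[Si](CC)(CC)CC)CCC=C(C)C | intermediate (not isolated)
9 | (3S)-3,7-dimethyl-3-(triethylsilyloxy)oct-6-en-1-ol | OCC[C@@](C)(O[Si](CC)(CC)CC)CCC=C(C)C | intermediate
10 | (3S)-3,7-dimethyl-3-(triethylsilyloxy)oct-6-enal | O=CC[C@@](C)(O[Si](CC)(CC)CC)CCC=C(C)C | intermediate
11 | (4S)-4,8-dimethyl-4-(triethylsilyloxy)non-7-en-1-yne | C#CC[C@@](C)(O[Si](CC)(CC)CC)CCC=C(C)C | intermediate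
12 | acetoxyacetone (2-oxopropyl acetate) | CC(=O)COC(C)=O | starting material
13 | (6S)-2-hydroxy-2,6,10-trimethyl-6-(triethylsilyloxy)undec-9-en-3-yn-1-yl acetate (both C2 epimers; present as its metal alkoxide) | CC(=O)OCC(C)(O)C#CC[C@@](C)(O[Si](CC)(CC)CC)CCC=C(C)C | intermediate (not isolated)
14 | (6S)-2,6,10-trimethyl-6-(triethylsilyloxy)undec-9-en-3-yne-1,2-diol (both C2 epimers) | OCC(C)(O)C#CC[C@@](C)(O[Si](CC)(CC)CC)CCC=C(C)C | intermediate
15 | 5-[(2S)-2,6-dimethyl-2-(triethylsilyloxy)hept-5-en-1-yl]-4-iodo-3-methyl-2,3-dihydrofuran-3-ol | CC1(O)COC(C[C@@](C)(O[Si](CC)(CC)CC)CCC=C(C)C)=C1I | intermediate (not isolated)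
16 | 2-[(2S)-2,6-dimethyl-2-(triethylsilyloxy)hept-5-en-1-yl]-3-iodo-4-methylfuran | Cc1coc(C[C@@](C)(O[Si](CC)(CC)CC)CCC=C(C)C)c1I | intermediate
17 | (6S)-7-(3-iodo-4-methylfuran-2-yl)-2,6-dimethyl-6-(triethylsilyloxy)heptane-2,3-diol | Cc1coc(C[C@@](C)(O[Si](CC)(CC)CC)CCC(O)C(C)(C)O)c1I | intermediate (not isolated)
18 | (4S)-5-(3-iodo-4-methylfuran-2-yl)-4-methyl-4-(triethylsilyloxy)pentanal | Cc1coc(C[C@@](C)(O[Si](CC)(CC)CC)CCC=O)c1I | intermediate
19 | alkylzinc iodide derived from 5 | I[Zn]C[C@H]1C(C)=CC[C@@H]2O[C@]12C | intermediate (not isolated)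
20 | (4S)-5-{3-[(1,3-dimethyl-7-oxabicyclo[4.1.0]hept-3-en-2-yl)methyl]-4-methylfuran-2-yl}-4-methyl-4-(triethylsilyloxy)pentanal, bicycle configured as in 4 | Cc1coc(C[C@@](C)(O[Si](CC)(CC)CC)CCC=O)c1C[C@H]1C(C)=CC[C@@H]2O[C@]12C | intermediate
21 | (4S)-5-{3-[(6-bromo-5-hydroxy-2,6-dimethylcyclohex-2-en-1-yl)methyl]-4-methylfuran-2-yl}-4-methyl-4-(triethylsilyloxy)pentanal, Br trans to OH | Cc1coc(C[C@@](C)(O[Si](CC)(CC)CC)CCC=O)c1C[C@H]1C(C)=CC[C@H](O)[C@@]1(C)Br | intermediate
22 | (4S)-5-{3-[(6-bromo-2,6-dimethyl-5-oxocyclohex-2-en-1-yl)methyl]-4-methylfuran-2-yl}-4-methyl-4-(triethylsilyloxy)pentanal | Cc1coc(C[C@@](C)(O[Si](CC)(CC)CC)CCC=O)c1C[C@H]1C(C)=CCC(=O)[C@@]1(C)Br | intermediate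
23 | 3-methylbutanal (isovaleraldehyde) | CC(C)CC=O | starting material
24 | diiodosamarium enolate of 22 (C14–O–SmI2, C14=C1) | Cc1coc(C[C@@](C)(O[Si](CC)(CC)CC)CCC=O)c1C[C@H]1C(C)=CCC(O[Sm](I)I)=C1C | intermediate (not isolated)
25 | diiodosamarium aldolate (ring B closed; C2–O–SmI2; C14 ketone) | O=C1CC=C(C)[C@@H]2Cc3c(C)coc3C[C@@](C)(O[Si](CC)(CC)CC)CC[C@H](O[Sm](I)I)[C@@]12C | intermediate (not isolated)
26 | samarium hemiacetal of 25 with 23 | O=C1CC=C(C)[C@@H]2Cc3c(C)coc3C[C@@](C)(O[Si](CC)(CC)CC)CC[C@H](OC(CC(C)C)O[Sm](I)I)[C@@]12C | intermediate (not isolated)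
27 | furan-fused A/B bicycle: C2 3-methylbutanoate, C14 hydroxyl, C5 OSiEt3, stereocenters as in target | O[C@H]1CC=C(C)[C@@H]2Cc3c(C)coc3C[C@@](C)(O[Si](CC)(CC)CC)CC[C@H](OC(=O)CC(C)C)[C@@]12C | intermediate
28 | C14 acetate of 27 | CC(=O)O[C@H]1CC=C(C)[C@@H]2Cc3c(C)coc3C[C@@](C)(O[Si](CC)(CC)CC)CC[C@H](OC(=O)CC(C)C)[C@@]12C | intermediate
29 | furan endoperoxide of 28 (peroxide bridge C19 to C7) | CC(=O)O[C@H]1CC=C(C)[C@@H]2CC3=C(C)C4OOC3(O4)C[C@@](C)(O[Si](CC)(CC)CC)CC[C@H](OC(=O)CC(C)C)[C@@]12C | intermediate (not isolated)
30 | γ-hydroxybutenolide (C7 hemiketal, both epimers) | CC(=O)O[C@H]1CC=C(C)[C@@H]2CC3=C(C)C(=O)OC3(O)C[C@@](C)(O[Si](CC)(CC)CC)CC[C@H](OC(=O)CC(C)C)[C@@]12C | intermediate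
31 | O5-triethylsilyl ether of the target | CC(=O)O[C@H]1CC=C(C)[C@@H]2CC3=C(C)C(=O)O/C3=C/[C@@](C)(O[Si](CC)(CC)CC)CC[C@H](OC(=O)CC(C)C)[C@@]12C | intermediate
32 | CNP0208239.1 | CC(=O)O[C@H]1CC=C(C)[C@@H]2CC3=C(C)C(=O)O/C3=C/[C@@](C)(O)CC[C@H](OC(=O)CC(C)C)[C@@]12C | target

**Step count**

Total: 19 steps. Longest linear sequence: 15 steps (6 to 32, steps 5–19); the ring-A branch (steps 1–4) joins at step 12.

**Steps most likely to fail**

Step 15. The ten-membered ring closure may be too slow, so that intermolecular aldol addition, pinacol-type reduction of the tethered aldehyde, or reversible opening of the samarium aldolate before hydride transfer takes over; closure through the cis-fused or C2-epimeric chair would also erode the stereochemical outcome. The fallback sets out from 22 and returns at 27. The ring is closed under irreversible, non-basic conditions with CrCl2 and LiI in THF at high dilution (chromium Reformatsky reaction, selective for the C–Br bond over the aldehyde), which should give the isolated β-hydroxy ketone F1. F1 is then treated with 23 and catalytic SmI2 in THF at −10 °C (Evans–Tishchenko reduction) to give 27.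

Step 3. The catalyst may discriminate poorly between the two enantiotopic ring alkenes, and over-oxidation to the bis-epoxide may compete. The fallback sets out from 3 and returns at 4. Epoxidation of 3 with dimethyldioxirane (acetone, −20 °C), anti to the CH2OH group, should give racemic material, that is 4 together with the enantiomeric epoxy alcohol F2. Lipase-catalysed acylation (vinyl acetate, tert-butyl methyl ether; enzyme screened for this sense) is expected to convert F2 into the acetate F3 and leave 4, which is separated by chromatography and enters step 4.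

Step 13. The cationic epoxide opening may be diverted into proton loss and aromatization of ring A, hydride shift to the ketone, bromide attack at the secondary carbon, or loss of the silyl ether under the mineral acid. The fallback sets out from 20 and returns at 27. Buffered acetolysis (AcOH, NaOAc, 40 °C) should open the epoxide to the hydroxy acetate F4 without strong acid. Dess–Martin oxidation then gives the α-acetoxy ketone F5, which SmI2 cleaves reductively to the same samarium enolate 24 under the conditions of step 15, so the route is rejoined at 27.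

Further compounds
F1 | step 15 | β-hydroxy ketone (ring B closed; free C2 hydroxyl; C14 ketone) | O=C1CC=C(C)[C@@H]2Cc3c(C)coc3C[C@@](C)(O[Si](CC)(CC)CC)CC[C@H](O)[C@@]12C
F2 | step 3 | enantiomeric epoxy alcohol, [(1S,2S,6R)-1,3-dimethyl-7-oxabicyclo[4.1.0]hept-3-en-2-yl]methanol | OC[C@@H]1C(C)=CC[C@H]2O[C@@]12C
F3 | step 3 | acetate of F2 | CC(=O)OC[C@@H]1C(C)=CC[C@H]2O[C@@]12C
F4 | step 13 | hydroxy acetate (tertiary acetate on C1, hydroxyl on C14) | Cc1coc(C[C@@](C)(O[Si](CC)(CC)CC)CCC=O)c1C[C@H]1C(C)=CC[C@H](O)[C@@]1(C)OC(C)=O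
F5 | step 13 | α-acetoxy ketone | Cc1coc(C[C@@](C)(O[Si](CC)(CC)CC)CCC=O)c1C[C@H]1C(C)=CCC(=O)[C@@]1(C)OC(C)=O
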